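## The problem

The target consists of two carbocyclic halves joined only by a CH2CH2 chain: a methylenecyclohexanol (ring A) and an octalin (rings B and C) whose ring-fusion carbons form a tetrasubstituted olefin and whose ring C carries a hydroquinone-methyl group, sulfated on the oxygen remote from the benzylic carbon. Ring A holds three contiguous stereocentres: the carbinol carbon, a quaternary carbon (methyl, homoprenyl) and the methine that bears the chain, with hydroxyl, homoprenyl and chain all equatorial. Within this triad the carbinol can direct the quaternary carbon, and the quaternary carbon can direct the methine. In ring C the secondary methyl carbon and the adjacent benzyl-bearing quaternary carbon can also control one another. The quaternary carbon of ring B (methyl, chain) lies across the flat ring-fusion olefin from the ring C centres, and the two halves are insulated by the chain, so absolute control has to be applied three separate times. The aryl hydrogen sulfate is acid-labile and must come last, and the hydroquinone is best carried as its dimethyl ether. The ring-fusion olefin sits between two quaternary carbons next to an electron-rich arene, so protonation invites 1,2-shifts or Friedel-Crafts closure; the exocyclic methylene and the prenyl olefin rule out strong acid, ozone and unselective hydrogenation. The key step is made possible by ring A: the quaternary carbon lies between the carbinol carbon and the methine, and the methine is alpha to the methylene-bearing carbon. With that carbon written as a carbonyl, ring A is a 4-oxy-3-methylcyclohex-2-enone that has taken homoprenyl at its beta carbon and the chain at its alpha carbon.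

## Retrosynthesis

**Sulfate and hydroquinone.** The S–O bond of target 35 is cut first, together with the ring A silyl ether, giving sodium sulfate 34 and hydroquinone 33. Keeping the ring A hydroxyl silylated until the end leaves the two phenols as the only sulfation sites, and their different steric environments decide between them. Hydroquinone 33 comes from dimethyl ether 31 through quinone 32, so the arene travels through the whole synthesis as a robust 2,5-dimethoxybenzyl group.

**Exocyclic methylene and methine.** The C=CH2 bond of 31 is cut to ketone 30. A ketone at this position makes the chain-bearing methine an alpha carbon. Ketone 30 is the conjugate-reduction product of alkylidene ketone 29, which is the dehydration product of aldol 27. Introducing the chain carbon as an aldehyde rather than an alkyl halide is preferred because the alpha carbon is neopentyl-like and would alkylate poorly. The oxygen is then removed by steps that also reset the methine under control of the neighbouring axial methyl group.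

**Key disconnection.** In 27 two ring A bonds are cut at once: quaternary carbon–homoprenyl and methine–chain. This leaves silyloxy enone 4, homoprenylmagnesium bromide 6 and octalin acetaldehyde 25, joined through silyl enol ether 26. Cutting here, rather than inside either half, divides the molecule into pieces of similar size. It also lets the one stereocentre of 4 set the quaternary carbon. The forward reaction must add anti to the silyloxy group at a beta,beta-disubstituted enone and then form a C–C bond at a hindered enol ether carbon.

**Enone 4 and Grignard 6.** Enone 4 is reached from silyl ether 3 by allylic oxidation of the ring CH2, 3 from allylic alcohol 2, and 2 from 2-methylcyclohex-2-en-1-one 1 by enantioselective carbonyl reduction. The carbinol is thus bought with one catalytic step on a cheap enone. Reagent 6 comes from bromide 5.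

**Ring B of the octalin.** Aldehyde 25 is the hydrolysis product of silyl enol ether 24. In 24 the bond between the ring B quaternary carbon and the ring-fusion carbon is cut, leading to alkenyl bromide 23, which carries a (Z)-trisubstituted allylic silyl ether. An intramolecular Heck reaction is chosen over a cycloaddition for three reasons: the ring-fusion olefin is present from the start as the alkenyl halide and never has to be moved by acid; the acetaldehyde arm appears at the right length; and a chiral ligand can set the insulated quaternary carbon.

**Side chain.** Bromide 23 is cut between the ring carbon and the first chain carbon, giving bromo enol triflate 15 and alkylborane 22, which is made from diene 21. The triflate of 15 is expected to couple before the bromide, so the two adjacent alkenyl carbons are addressed in turn. Diene 21 comes from alkenyl iodide 19 and allylboronate 20. Iodide 19 comes from (Z)-3-iodobut-2-en-1-ol 18 and hence from but-2-yn-1-ol 16, which fixes the olefin geometry.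

**Ring C.** Triflate 15 comes from bromo ketone 13 and this from ketone 11. The quaternary carbon of 11 blocks one alpha position, so only one enolate is possible. Ketone 11 is cut at the benzylic bond and at the secondary methyl group, giving silyl enol ether 8, benzyl bromide 9 and again enone 1. Catalytic asymmetric methyl addition sets the secondary centre, and alkylation anti to it sets the quaternary one. One commercial enone therefore feeds both halves.

## Roads not taken

**Alternative 1:** Ring C would be cut at two bonds: between its quaternary carbon and the ring-fusion carbon, and between the secondary methyl carbon and the adjacent CH2. The forward step is a Diels–Alder reaction of (E)-2-methylbut-2-enal with the ring B vinylcyclohexene A1 under a chiral oxazaborolidinium triflimide, giving octalin aldehyde A2.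
- Merits: one catalytic step closes ring C and sets both methyl-bearing carbons, cis to each other through the dienophile geometry. The chosen plan needs two steps (5 and 6) for the same centres, so in this respect the alternative is better.
- Weak points: the dienophile is trisubstituted and sluggish. The new olefin lies one position away from the ring fusion and must be isomerised. The formyl group must be turned into the dimethoxybenzyl group by aryl addition to a neopentyl aldehyde and benzylic deoxygenation, both next to an olefin that ionises easily.
- Comparison: the chosen plan introduces the arene at its final oxidation level by a simple enolate alkylation and never moves the ring-fusion olefin. Alternative 1 also leaves the union with ring A unsolved, which the chosen key step achieves while creating the ring A quaternary carbon.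

**Alternative 2:** Ring B would be cut at two bonds: between its quaternary carbon and the ring-fusion carbon, and at the CH2–CH2 bond opposite. The forward step is an enantioselective Diels–Alder reaction of methacrolein with the ring C diene A3 under a chiral oxazaborolidinium triflimide, giving octalin aldehyde A4.
- Merits: A3 is available from ketone 11 in two steps, and the cycloaddition forms the insulated quaternary carbon under catalyst control. Aldehyde 25 would be reached from 11 in about six steps, against five linear steps plus three for the side chain in the chosen route. In step count for the octalin this road is the better one.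
- Weak points: the adduct carries its olefin one bond away from the ring fusion, and moving it means protonating between two quaternary carbons beside the dimethoxyarene. The formyl group is also one carbon short and must be homologated at a neopentyl position.
- Comparison: the chosen plan creates the tetrasubstituted olefin and the acetaldehyde arm in their final positions. The cycloaddition is therefore kept only as the reserve for step 13. As a strategy for the whole molecule it still requires the ring A union used here.

**Alternative 3:** Ring A would be cut between its quaternary carbon and the methine. The forward step is Lewis-acid opening (Et2AlCl or BF3·OEt2) of epoxy allylsilane A5 at the tertiary epoxide carbon, with the allylsilane attacking with inversion and loss of Me3Si, giving ring A alcohol A6.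
- Merits: all three ring A stereocentres and the exocyclic methylene come from one chair-like closure. No ketone needs methylenation and no epimerisable methine is carried, which is better than the four-step adjustment (steps 15 to 18) in the chosen plan.
- Weak points: A5 needs a geometrically pure trisubstituted epoxide made enantioselectively in the presence of a second trisubstituted (prenyl) olefin. Hydride and methyl shifts compete with closure. The chain between the two halves would then have to be formed between a hindered CH2 on ring A and a neopentyl CH2 on the octalin, and an olefination route would require selective saturation beside the exocyclic methylene and the prenyl olefin.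
- Comparison: the chosen plan forms the inter-fragment bond as an aldehyde addition and removes the extra unsaturation as a conjugated enone, which a copper hydride reduces without touching the isolated olefins.

Key step: step 15

Assumptions (remarks on the chemistry):
- The target is taken as the free aryl hydrogen sulfate as drawn. It is released from its sodium salt in the last operation.
- The ligand enantiomers written in steps 5 and 13 are assumed to give the sense shown. The antipodal ligand is used if the first run shows the opposite.
- A stereocentre or olefin without descriptor in a SMILES string denotes a mixture that converges later.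

## Route

Step 1
Reactants: 1 2-methylcyclohex-2-en-1-one
Product: 2 (S)-2-methylcyclohex-2-en-1-ol
Conditions: (R)-Me-CBS oxazaborolidine (10 mol%), BH3·SMe2, THF, −20 °C; MeOH quench
Reagents that add atoms: none
Why: Corey–Bakshi–Shibata reduction; the alkenyl branch with its alpha methyl group acts as the large substituent, so the (R)-catalyst should deliver hydride to the face that gives the (S)-allylic alcohol, and alpha-substituted cyclohexenones are a favourable substrate class.

Step 2
Reactants: 2 (S)-2-methylcyclohex-2-en-1-ol
Product: 3 (S)-tert-butyldimethylsilyl ether of 2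
Conditions: TBSCl, imidazole, DMF, rt
Reagents that add atoms: tert-butyldimethylsilyl chloride, CC(C)(C)[Si](C)(C)Cl
Why: Standard silylation of a secondary alcohol; the bulky silyl ether later directs the conjugate addition and lasts until step 21.

Step 3
Reactants: 3 silyl ether
Product: 4 (S)-4-[(tert-butyldimethylsilyl)oxy]-3-methylcyclohex-2-en-1-one
Conditions: Rh2(cap)4 (cap = caprolactamate, 1 mol%), t-BuOOH (70% aq.), K2CO3, CH2Cl2, rt
Reagents that add atoms: tert-butyl hydroperoxide, CC(C)(C)OO
Why: Radical allylic oxidation of a 1-substituted cyclohexene to the 3-substituted enone; the ring CH2 next to the olefinic CH is the most accessible allylic position, while the C–H on the silyloxy carbon is shielded, and the carbinol stereocentre is not involved.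

Step 4
Reactants: 5 5-bromo-2-methylpent-2-ene
Product: 6 (4-methylpent-3-en-1-yl)magnesium bromide
Conditions: Mg turnings, I2 (trace), THF, rt
Reagents that add atoms: magnesium, [Mg]
Why: Grignard formation from a primary homoallylic bromide; the trisubstituted olefin is inert.

Step 5
Reactants: 1 2-methylcyclohex-2-en-1-one
Product: 8 (S)-[(2,3-dimethylcyclohex-1-en-1-yl)oxy]trimethylsilane, via aluminium enolate 7 (not isolated)
Conditions: Me3Al, Cu(O2CC4H3S) (copper thiophene-2-carboxylate, 2 mol%), phosphoramidite L* [(S)-binaphthol, N,N-bis((R)-1-phenylethyl)] (4 mol%), Et2O, −30 °C; then Me3SiOTf, THF, −30 to 0 °C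
Reagents that add atoms: trimethylaluminium, C[Al](C)C; trimethylsilyl trifluoromethanesulfonate, C[Si](C)(C)OS(=O)(=O)C(F)(F)F
Why: Copper-catalysed asymmetric conjugate addition of a trialkylaluminium, a reaction type that tolerates the alpha-methyl enone; the ligand sets the secondary methyl centre (3S), and O-silylation of the aluminium enolate keeps the enolate regiochemistry for step 6.

Step 6
Reactants: 8 silyl enol ether; 9 2-(bromomethyl)-1,4-dimethoxybenzene
Product: 11 (2R,3S)-2-(2,5-dimethoxybenzyl)-2,3-dimethylcyclohexan-1-one, via lithium enolate 10 (not isolated)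
Conditions: MeLi, THF, 0 °C to rt; then 9, HMPA, −78 to −20 °C
Reagents that add atoms: none
Why: Regiospecific enolate generation by Si–O cleavage followed by C-alkylation; the benzyl bromide approaches anti to the pseudoaxial C3 methyl group, giving the quaternary carbon with the two methyl groups cis.

Step 7
Reactants: 11 benzyl ketone
Product: 13 6-bromo derivative of 11 (both C6 epimers), via lithium enolate 12 (not isolated)
Conditions: LiN(i-Pr)2, THF, −78 °C; then NBS, −78 °C
Reagents that add atoms: N-bromosuccinimide, O=C1CCC(=O)N1Br
Why: Alpha-bromination through the enolate; the quaternary carbon leaves only one enolisable position, and at −78 °C the enolate outcompetes the dimethoxyarene for electrophilic bromine, while the new centre is removed in step 8.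

Step 8
Reactants: 13 bromo ketone
Product: 15 (5S,6R)-2-bromo-6-(2,5-dimethoxybenzyl)-5,6-dimethylcyclohex-1-en-1-yl trifluoromethanesulfonate, via potassium bromoenolate 14 (not isolated)
Conditions: KN(SiMe3)2, THF, −78 °C; then PhNTf2, −78 to 0 °C
Reagents that add atoms: N-phenylbis(trifluoromethanesulfonimide), O=S(=O)(N(c1ccccc1)S(=O)(=O)C(F)(F)F)C(F)(F)F
Why: Enol triflate formation; the only acidic hydrogen is the one on the bromine-bearing carbon, so deprotonation and O-sulfonylation give the 2-bromoalkenyl triflate as a single regioisomer.

Step 9
Reactants: 16 but-2-yn-1-ol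
Product: 18 (Z)-3-iodobut-2-en-1-ol, via cyclic alkenylaluminate 17 (not isolated)
Conditions: NaAlH2(OCH2CH2OMe)2, THF, 0 °C to rt; then I2, −78 °C
Reagents that add atoms: iodine, II
Why: Hydroxyl-directed trans-hydroalumination of a propargylic alcohol followed by iodinolysis with retention; the five-membered aluminate fixes aluminium, and then iodine, on C3 cis to the CH2O group.

Step 10
Reactants: 18 (Z)-3-iodobut-2-en-1-ol
Product: 19 (Z)-tert-butyl[(3-iodobut-2-en-1-yl)oxy]dimethylsilane
Conditions: TBSCl, imidazole, CH2Cl2, rt
Reagents that add atoms: tert-butyldimethylsilyl chloride, CC(C)(C)[Si](C)(C)Cl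
Why: Standard silylation; the allylic silyl ether is the group that later ends the Heck reaction as an enol ether.

Step 11
Reactants: 19 alkenyl iodide; 20 2-allyl-4,4,5,5-tetramethyl-1,3,2-dioxaborolane
Product: 21 (Z)-tert-butyldimethyl[(3-methylhexa-2,5-dien-1-yl)oxy]silane
Conditions: Pd(dppf)Cl2 (5 mol%), CsF, THF, 65 °C
Reagents that add atoms: none
Why: Suzuki–Miyaura allylation of an alkenyl iodide, which proceeds with retention of olefin geometry and gives the skipped diene with the new chain cis to the silyloxymethyl group.

Step 12
Reactants: 21 skipped diene; 15 bromo enol triflate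
Product: 23 alkenyl bromide with the C6 side chain, via alkylborane 22 (not isolated)
Conditions: 9-BBN-H, THF, 0 °C to rt; then 15, Pd(dppf)Cl2 (10 mol%), AsPh3, Cs2CO3, DMF/H2O, rt
Reagents that add atoms: none
Why: Hydroboration of the terminal olefin and B-alkyl Suzuki–Miyaura coupling; alkenyl triflates add to zerovalent palladium faster than a tetrasubstituted alkenyl bromide, the order used in sequential couplings of 2-bromoalkenyl triflates, so the chain should enter at the triflate carbon and the bromide is kept for step 13.

Step 13
Reactants: 23 alkenyl bromide
Product: 24 octalin silyl enol ether (E/Z mixture)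
Conditions: Pd(OAc)2 (10 mol%), (R)-BINAP (20 mol%), Ag3PO4, CaCO3, NMP, 80 °C
Reagents that add atoms: none
Why: Asymmetric intramolecular Heck reaction (6-exo-trig) through a cationic BINAP–palladium alkenyl generated by silver-assisted bromide abstraction; enantioface-selective insertion of the (Z)-olefin forms the ring B quaternary carbon (1R) under ligand control, and beta-hydride elimination can only occur towards the silyloxymethyl group. The ring-fusion olefin is the original alkenyl unit and is not moved.

Step 14
Reactants: 24 silyl enol ether
Product: 25 2-[(1R,5R,6S)-5-(2,5-dimethoxybenzyl)-1,5,6-trimethyl-1,2,3,4,5,6,7,8-octahydronaphthalen-1-yl]acetaldehyde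
Conditions: Bu4NF, AcOH, THF, 0 °C
Reagents that add atoms: none
Why: Fluoride cleavage of a silyl enol ether with buffered protonation; no mineral acid touches the ring-fusion olefin, and the aldehyde has no epimerisable centre.

Step 15
Reactants: 4 silyloxy enone; 6 homoprenylmagnesium bromide; 25 octalin acetaldehyde
Product: 27 aldol adduct (epimers at ring C2 and at the carbinol), via silyl enol ether 26 (not isolated)
Conditions: CuBr·SMe2 (10 mol%), Me3SiCl, HMPA, THF, −78 °C; Et3N, pentane, filtration, evaporation; then 25, TiCl4, CH2Cl2, −78 °C
Reagents that add atoms: none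
Why: The Grignard reagent transmetalates to copper, and the organocopper adds to C3 of enone 4 in a Me3SiCl-accelerated conjugate addition; the enolate is silylated as it forms and gives silyl enol ether 26 as a single regioisomer. After removal of magnesium salts and excess Grignard reagent, TiCl4 activates aldehyde 25 and 26 adds through C2 in an open Mukaiyama aldol transition state, so the C3–homoprenyl and C2–chain bonds are made in one operation and no ring is closed. The closest known reaction type is the three-component coupling of 4-silyloxycycloalkenones by organocopper conjugate addition and aldehyde trapping of the enolate, used here in its silyl enol ether form because the beta,beta-disubstituted enone needs Me3SiCl activation. The new quaternary centre (3S) is controlled by the C4 silyloxy stereocentre: the copper reagent attacks the face opposite the silyloxy group, which places homoprenyl trans to oxygen. The methine and carbinol centres formed in the aldol are not relied upon, since both are erased in step 16 and the methine is reset in step 17. The step needs 1,4- over 1,2-addition (secured by copper catalysis with Me3SiCl), a single enolate regioisomer (secured because conjugate addition can only give the C1–C2 enol ether) and aldehyde-selective C–C bond formation (secured by TiCl4 at −78 °C, which leaves the aryl ethers, the silyl ether and the isolated olefins alone).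

Step 16
Reactants: 27 aldol adduct
Product: 29 2-alkylidene ketone (olefin geometry immaterial), via mesylate 28 (not isolated)
Conditions: MsCl, Et3N, CH2Cl2, 0 °C; then DBU, rt
Reagents that add atoms: none
Why: Dehydration of a beta-hydroxy ketone by mesylation and E1cB elimination; sulfonylation first blocks retro-aldol cleavage, and both carbinol epimers and both C2 epimers converge on the same enone.

Step 17
Reactants: 29 alkylidene ketone
Product: 30 (2S,3S,4S)-ketone with the saturated chain
Conditions: [(Ph3P)CuH]6, C6H6, degassed H2O, rt
Reagents that add atoms: none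
Why: Copper hydride conjugate reduction, selective for the enone over the three isolated olefins; the copper enolate is protonated at C2 on the face opposite the axial C3 methyl group, which places the chain equatorial, cis to methyl and trans to homoprenyl. This is also the epimer expected to be favoured at equilibrium.

Step 18
Reactants: 30 ketone
Product: 31 exocyclic methylene compound
Conditions: Cp2TiMe2, toluene/THF, 70 °C, dark
Reagents that add atoms: dimethyltitanocene, C[Ti](C)(C1C=CC=C1)C1C=CC=C1
Why: Petasis olefination through the titanium methylidene formed on heating; the reagent is not basic, so the epimerisable C2 methine set in step 17 is not disturbed, which a phosphorus ylide could not guarantee.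

Step 19
Reactants: 31 dimethyl ether
Product: 33 hydroquinone, via quinone 32 (not isolated)
Conditions: (NH4)2Ce(NO3)6, MeCN/H2O, 0 °C; then aq. Na2S2O4
Reagents that add atoms: water, O
Why: Oxidative demethylation of a 1,4-dimethoxyarene to the benzoquinone by the tetravalent cerium salt, which is much faster at 0 °C than oxidation of the isolated olefins, followed by dithionite reduction of the quinone during work-up.

Step 20
Reactants: 33 hydroquinone
Product: 34 sodium aryl sulfate (sulfate on the oxygen meta to the benzylic carbon)
Conditions: SO3·pyridine (1.1 equiv), pyridine, 0 °C; aq. NaHCO3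
Reagents that add atoms: sulfur trioxide–pyridine, O=S(=O)([O-])[n+]1ccccc1; sodium hydrogen carbonate, [Na+].OC([O-])=O
Why: O-sulfation of a phenol; the phenol ortho to the neopentyl-type benzylic substituent is shielded, so the reagent should take the distal hydroxyl, and the ring A alcohol is still silylated and cannot compete.

Step 21
Reactants: 34 sodium aryl sulfate
Product: 35 target hydrogen sulfate
Conditions: Bu4NF, THF, 45 °C; then cold 0.1 M HCl, EtOAc extraction
Reagents that add atoms: none
Why: Fluoride desilylation of the hindered secondary silyl ether, to which aryl sulfate anions are stable; brief cold acidification gives the free hydrogen sulfate without isomerising the exocyclic methylene.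

## Compound list

Oct = (1R,5R,6S)-5-(2,5-dimethoxybenzyl)-1,5,6-trimethyl-1,2,3,4,5,6,7,8-octahydronaphthalen-1-yl

1 | 2-methylcyclohex-2-en-1-one | CC1=CCCCC1=O | starting material
2 | (S)-2-methylcyclohex-2-en-1-ol | CC1=CCCC[C@@H]1O | intermediate
3 | (S)-tert-butyldimethyl[(2-methylcyclohex-2-en-1-yl)oxy]silane | CC1=CCCC[C@@H]1O[Si](C)(C)C(C)(C)C | intermediate
4 | (S)-4-[(tert-butyldimethylsilyl)oxy]-3-methylcyclohex-2-en-1-one | O=C1CC[C@H](O[Si](C)(C)C(C)(C)C)C(C)=C1 | intermediate
5 | 5-bromo-2-methylpent-2-ene | CC(C)=CCCBr | starting material
6 | (4-methylpent-3-en-1-yl)magnesium bromide | CC(C)=CCC[Mg]Br | intermediate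
7 | dimethylaluminium (S)-2,3-dimethylcyclohex-1-en-1-olate | C[C@H]1CCCC(O[Al](C)C)=C1C | intermediate
8 | (S)-[(2,3-dimethylcyclohex-1-en-1-yl)oxy]trimethylsilane | C[C@H]1CCCC(O[Si](C)(C)C)=C1C | intermediate
9 | 2-(bromomethyl)-1,4-dimethoxybenzene | COc1ccc(OC)c(CBr)c1 | starting material
10 | lithium (S)-2,3-dimethylcyclohex-1-en-1-olate | C[C@H]1CCCC(O[Li])=C1C | intermediate
11 | (2R,3S)-2-(2,5-dimethoxybenzyl)-2,3-dimethylcyclohexan-1-one | O=C1CCC[C@H](C)[C@@]1(C)Cc1cc(OC)ccc1OC | intermediate
12 | lithium (5S,6R)-6-(2,5-dimethoxybenzyl)-5,6-dimethylcyclohex-1-en-1-olate | [Li]OC1=CCC[C@H](C)[C@@]1(C)Cc1cc(OC)ccc1OC | intermediate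
13 | (2R,3S)-6-bromo-2-(2,5-dimethoxybenzyl)-2,3-dimethylcyclohexan-1-one (C6 epimers) | O=C1C(Br)CC[C@H](C)[C@@]1(C)Cc1cc(OC)ccc1OC | intermediate
14 | potassium (5S,6R)-2-bromo-6-(2,5-dimethoxybenzyl)-5,6-dimethylcyclohex-1-en-1-olate | [K]OC1=C(Br)CC[C@H](C)[C@@]1(C)Cc1cc(OC)ccc1OC | intermediate
15 | (5S,6R)-2-bromo-6-(2,5-dimethoxybenzyl)-5,6-dimethylcyclohex-1-en-1-yl trifluoromethanesulfonate | O=S(=O)(OC1=C(Br)CC[C@H](C)[C@@]1(C)Cc1cc(OC)ccc1OC)C(F)(F)F | intermediate
16 | but-2-yn-1-ol | CC#CCO | starting material
17 | sodium 2,2-bis(2-methoxyethoxy)-3-methyl-2,5-dihydro-1,2-oxaaluminol-2-uide (cyclic alkenylaluminate) | CC1=CCO[Al-]1(OCCOC)OCCOC.[Na+] | intermediate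
18 | (Z)-3-iodobut-2-en-1-ol | C/C(I)=C/CO | intermediate
19 | (Z)-tert-butyl[(3-iodobut-2-en-1-yl)oxy]dimethylsilane | C/C(I)=C/CO[Si](C)(C)C(C)(C)C | intermediate
20 | 2-allyl-4,4,5,5-tetramethyl-1,3,2-dioxaborolane | C=CCB1OC(C)(C)C(C)(C)O1 | starting material
21 | (Z)-tert-butyldimethyl[(3-methylhexa-2,5-dien-1-yl)oxy]silane | C=CC/C(C)=C\CO[Si](C)(C)C(C)(C)C | intermediate
22 | (Z)-9-{6-[(tert-butyldimethylsilyl)oxy]-4-methylhex-4-en-1-yl}-9-borabicyclo[3.3.1]nonane | C/C(CCCB1C2CCCC1CCC2)=C/CO[Si](C)(C)C(C)(C)C | intermediate
23 | (Z)-{[6-((5S,6R)-2-bromo-6-(2,5-dimethoxybenzyl)-5,6-dimethylcyclohex-1-en-1-yl)-3-methylhex-2-en-1-yl]oxy}(tert-butyl)dimethylsilane | C/C(CCCC1=C(Br)CC[C@H](C)[C@@]1(C)Cc1cc(OC)ccc1OC)=C/CO[Si](C)(C)C(C)(C)C | intermediate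
24 | tert-butyldimethyl{[2-(Oct)ethenyl]oxy}silane (E/Z mixture) | CC(C)(C)[Si](C)(C)OC=C[C@@]1(C)CCCC2=C1CC[C@H](C)[C@@]2(C)Cc1cc(OC)ccc1OC | intermediate
25 | 2-(Oct)acetaldehyde | O=CC[C@@]1(C)CCCC2=C1CC[C@H](C)[C@@]2(C)Cc1cc(OC)ccc1OC | intermediate
26 | tert-butyldimethyl{[(1S,2S)-2-methyl-2-(4-methylpent-3-en-1-yl)-4-(trimethylsilyloxy)cyclohex-3-en-1-yl]oxy}silane | C[Si](C)(C)OC1=C[C@](C)(CCC=C(C)C)[C@@H](O[Si](C)(C)C(C)(C)C)CC1 | intermediate
27 | (3S,4S)-4-[(tert-butyldimethylsilyl)oxy]-2-[1-hydroxy-2-(Oct)ethyl]-3-methyl-3-(4-methylpent-3-en-1-yl)cyclohexan-1-one (epimers at C2 and at the carbinol) | O=C1CC[C@H](O[Si](C)(C)C(C)(C)C)[C@@](C)(CCC=C(C)C)C1C(O)C[C@@]1(C)CCCC2=C1CC[C@H](C)[C@@]2(C)Cc1cc(OC)ccc1OC | intermediate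
28 | methanesulfonate of the carbinol of 27 | O=C1CC[C@H](O[Si](C)(C)C(C)(C)C)[C@@](C)(CCC=C(C)C)C1C(OS(C)(=O)=O)C[C@@]1(C)CCCC2=C1CC[C@H](C)[C@@]2(C)Cc1cc(OC)ccc1OC | intermediate
29 | (3S,4S)-4-[(tert-butyldimethylsilyl)oxy]-3-methyl-3-(4-methylpent-3-en-1-yl)-2-[2-(Oct)ethylidene]cyclohexan-1-one | O=C1CC[C@H](O[Si](C)(C)C(C)(C)C)[C@@](C)(CCC=C(C)C)C1=CC[C@@]1(C)CCCC2=C1CC[C@H](C)[C@@]2(C)Cc1cc(OC)ccc1OC | intermediate
30 | (2S,3S,4S)-4-[(tert-butyldimethylsilyl)oxy]-3-methyl-3-(4-methylpent-3-en-1-yl)-2-[2-(Oct)ethyl]cyclohexan-1-one | O=C1CC[C@H](O[Si](C)(C)C(C)(C)C)[C@@](C)(CCC=C(C)C)[C@@H]1CC[C@@]1(C)CCCC2=C1CC[C@H](C)[C@@]2(C)Cc1cc(OC)ccc1OC | intermediate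
31 | tert-butyldimethyl{[(1S,2S,3R)-2-methyl-2-(4-methylpent-3-en-1-yl)-4-methylidene-3-[2-(Oct)ethyl]cyclohexyl]oxy}silane | C=C1CC[C@H](O[Si](C)(C)C(C)(C)C)[C@@](C)(CCC=C(C)C)[C@@H]1CC[C@@]1(C)CCCC2=C1CC[C@H](C)[C@@]2(C)Cc1cc(OC)ccc1OC | intermediate
32 | quinone: 31 with the 2,5-dimethoxyphenyl ring replaced by 3,6-dioxocyclohexa-1,4-dien-1-yl | C=C1CC[C@H](O[Si](C)(C)C(C)(C)C)[C@@](C)(CCC=C(C)C)[C@@H]1CC[C@@]1(C)CCCC2=C1CC[C@H](C)[C@@]2(C)CC1=CC(=O)C=CC1=O | intermediate
33 | hydroquinone: 31 with the 2,5-dimethoxyphenyl ring replaced by 2,5-dihydroxyphenyl | C=C1CC[C@H](O[Si](C)(C)C(C)(C)C)[C@@](C)(CCC=C(C)C)[C@@H]1CC[C@@]1(C)CCCC2=C1CC[C@H](C)[C@@]2(C)Cc1cc(O)ccc1O | intermediate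
34 | sodium aryl sulfate: 33 with the hydroxyl meta to the benzylic carbon as its O-sulfonate sodium salt | C=C1CC[C@H](O[Si](C)(C)C(C)(C)C)[C@@](C)(CCC=C(C)C)[C@@H]1CC[C@@]1(C)CCCC2=C1CC[C@H](C)[C@@]2(C)Cc1cc(OS(=O)(=O)[O-])ccc1O.[Na+] | intermediate
35 | target: 4-hydroxy-3-{[(1R,2S,5R)-5-{2-[(1S,2R,6S)-6-hydroxy-1-methyl-1-(4-methylpent-3-en-1-yl)-3-methylidenecyclohex-2-yl]ethyl}-1,2,5-trimethyl-1,2,3,4,5,6,7,8-octahydronaphthalen-1-yl]methyl}phenyl hydrogen sulfate, drawn as in the SMILES | C=C1CC[C@H](O)[C@@](C)(CCC=C(C)C)[C@@H]1CC[C@@]1(C)CCCC2=C1CC[C@H](C)[C@@]2(C)Cc1cc(OS(=O)(=O)O)ccc1O | target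

## Step count and risks

Total step count: 21 steps.
Longest linear sequence: 14 steps (steps 5 to 8 and 12 to 21, from 1).

**Step 15 (key step).** Carbon–carbon bond formation at the neopentyl C2 of 26 may be slow, so that desilylation to the simple ketone, or retro-aldol cleavage of the titanium aldolate on work-up, overtakes the addition. Fallback: it sets out from 26, now freed of salts and used as isolated material, and from 25. Methyllithium cleaves the Si–O bond of 26 to give the lithium enolate F1. This adds to 25 at −78 °C through a closed, metal-bound six-membered transition state (after exchange to zinc if proton transfer intervenes) instead of the open Lewis-acid pathway. The adduct is 27, where the route is rejoined.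

**Step 12.** Palladium may insert into the C–Br bond in competition with the triflate, or transmetalation at the congested tetrasubstituted carbon may be slow enough for protodeboronation to consume 22. Fallback: it sets out from 15 and builds the chain in two couplings, each with secured site selectivity. A Stille coupling with allyltributylstannane in the presence of LiCl, conditions under which triflates react before bromides, gives the allyl bromoalkene F2. 9-BBN-H then hydroborates only the terminal olefin to give the alkylborane F3. F3 is coupled with the alkenyl iodide 19, which adds to zerovalent palladium far faster than the hindered ring bromide. This gives 23, where the route is rejoined.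

**Step 13.** Oxidative addition of the hindered alkenyl bromide may be sluggish, or the ligand may discriminate poorly between the olefin faces at a centre remote from the existing stereocentres, giving the ring B epimer as well. Fallback: it sets out from 11 and replaces the Heck closure by a cycloaddition.
- KN(SiMe3)2 and PhNTf2 give the enol triflate F4.
- Coupling with potassium vinyltrifluoroborate gives the diene F5, which is identical with A3.
- Methacrolein and the chiral oxazaborolidinium triflimide give the aldehyde F6, which is identical with A4.
- Wittig reaction with methoxymethylenetriphenylphosphorane gives the enol ether F7, and mild hydrolysis gives the homologated aldehyde F8.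
- Migration of the trisubstituted olefin into the ring fusion (RhCl3·3H2O in ethanol) gives 25, where the route is rejoined.

This last migration beside the electron-rich arene is the reason the cycloaddition is held in reserve.

**Step 17.** The copper enolate may be protonated from the wrong face, or the methine may epimerise on handling, leaving a mixture at C2. Fallback: it sets out from 29 and gives up kinetic control. The reduction is run without regard to face, giving 30 together with its C2 epimer F9. The mixture is equilibrated with NaOMe in MeOH, where the epimer with the chain equatorial should predominate, and the minor isomer is recycled. The route is rejoined at 30.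

**Step 20.** Sulfation may occur on the shielded phenol or on both phenols if the steric difference is too small. Fallback: it sets out from 33 and differentiates the phenols by acylation. Ac2O and pyridine give the diacetate F10. The less hindered acetate is removed selectively (NH4OAc in aqueous MeOH) to give the mono-acetate F11. Sulfation of its free distal phenol gives the acetate sulfate F12, and K2CO3 in MeOH removes the remaining acetate without touching the sulfate. The route is rejoined at 34.

## Further compounds

F1 | step 15 | lithium (4S,5S)-4-[(tert-butyldimethylsilyl)oxy]-5-methyl-5-(4-methylpent-3-en-1-yl)cyclohex-1-en-1-olate... (lithium enolate of the conjugate adduct) | [Li]OC1=C[C@](C)(CCC=C(C)C)[C@@H](O[Si](C)(C)C(C)(C)C)CC1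
F2 | step 12 | 2-{[(1R,6S)-2-allyl-3-bromo-1,6-dimethylcyclohex-2-en-1-yl]methyl}-1,4-dimethoxybenzene | C=CCC1=C(Br)CC[C@H](C)[C@@]1(C)Cc1cc(OC)ccc1OC
F3 | step 12 | 9-{3-[(5S,6R)-2-bromo-6-(2,5-dimethoxybenzyl)-5,6-dimethylcyclohex-1-en-1-yl]propyl}-9-borabicyclo[3.3.1]nonane | C(CCB1C2CCCC1CCC2)C1=C(Br)CC[C@H](C)[C@@]1(C)Cc1cc(OC)ccc1OC
F4 | step 13 | (5S,6R)-6-(2,5-dimethoxybenzyl)-5,6-dimethylcyclohex-1-en-1-yl trifluoromethanesulfonate | O=S(=O)(OC1=CCC[C@H](C)[C@@]1(C)Cc1cc(OC)ccc1OC)C(F)(F)F
F5 | step 13 | 2-{[(1R,6S)-1,6-dimethyl-2-vinylcyclohex-2-en-1-yl]methyl}-1,4-dimethoxybenzene | C=CC1=CCC[C@H](C)[C@@]1(C)Cc1cc(OC)ccc1OC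
F6 | step 13 | (1S,5R,6S)-5-(2,5-dimethoxybenzyl)-1,5,6-trimethyl-1,2,3,5,6,7,8,8a-octahydronaphthalene-1-carbaldehyde (ring-fusion methine epimers) | O=C[C@@]1(C)CCC=C2C1CC[C@H](C)[C@@]2(C)Cc1cc(OC)ccc1OC
F7 | step 13 | methyl enol ether from F6 (2-methoxyethenyl in place of formyl, E/Z mixture) | COC=C[C@@]1(C)CCC=C2C1CC[C@H](C)[C@@]2(C)Cc1cc(OC)ccc1OC
F8 | step 13 | 2-[(1R,5R,6S)-5-(2,5-dimethoxybenzyl)-1,5,6-trimethyl-1,2,3,5,6,7,8,8a-octahydronaphthalen-1-yl]acetaldehyde (olefin not yet in the ring fusion) | O=CC[C@@]1(C)CCC=C2C1CC[C@H](C)[C@@]2(C)Cc1cc(OC)ccc1OC
F9 | step 17 | (2R,3S,4S)-epimer of 30 (chain cis to homoprenyl) | O=C1CC[C@H](O[Si](C)(C)C(C)(C)C)[C@@](C)(CCC=C(C)C)[C@H]1CC[C@@]1(C)CCCC2=C1CC[C@H](C)[C@@]2(C)Cc1cc(OC)ccc1OC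
F10 | step 20 | diacetate of hydroquinone 33 | C=C1CC[C@H](O[Si](C)(C)C(C)(C)C)[C@@](C)(CCC=C(C)C)[C@@H]1CC[C@@]1(C)CCCC2=C1CC[C@H](C)[C@@]2(C)Cc1cc(OC(C)=O)ccc1OC(C)=O
F11 | step 20 | mono-acetate of 33 (acetate on the oxygen ortho to the benzylic carbon) | C=C1CC[C@H](O[Si](C)(C)C(C)(C)C)[C@@](C)(CCC=C(C)C)[C@@H]1CC[C@@]1(C)CCCC2=C1CC[C@H](C)[C@@]2(C)Cc1cc(O)ccc1OC(C)=O
F12 | step 20 | sodium sulfate of F11 (acetate retained) | C=C1CC[C@H](O[Si](C)(C)C(C)(C)C)[C@@](C)(CCC=C(C)C)[C@@H]1CC[C@@]1(C)CCCC2=C1CC[C@H](C)[C@@]2(C)Cc1cc(OS(=O)(=O)[O-])ccc1OC(C)=O.[Na+]
A1 | alternative 1 | tert-butyl[2-(1-methyl-2-vinylcyclohex-2-en-1-yl)ethoxy]diphenylsilane (ring B diene, single enantiomer) | C=CC1=CCCC[C@]1(C)CCO[Si](c1ccccc1)(c1ccccc1)C(C)(C)C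
A2 | alternative 1 | octalin aldehyde from the tiglic aldehyde cycloaddition (ring-fusion methine epimers) | O=C[C@]1(C)[C@@H](C)CC=C2C1CCC[C@]2(C)CCO[Si](c1ccccc1)(c1ccccc1)C(C)(C)C
A3 | alternative 2 | 2-{[(1R,6S)-1,6-dimethyl-2-vinylcyclohex-2-en-1-yl]methyl}-1,4-dimethoxybenzene (ring C diene) | C=CC1=CCC[C@H](C)[C@@]1(C)Cc1cc(OC)ccc1OC
A4 | alternative 2 | octalin aldehyde from the methacrolein cycloaddition (ring-fusion methine epimers) | O=C[C@@]1(C)CCC=C2C1CC[C@H](C)[C@@]2(C)Cc1cc(OC)ccc1OC
A5 | alternative 3 | (Z)-epoxy allylsilane: tert-butyldiphenylsilyl ether of 3-[(trimethylsilyl)methyl]-5-[3-methyl-3-(4-methylpent-3-en-1-yl)oxiran-2-yl]pent-2-en-1-ol | C[Si](C)(C)C/C(CC[C@@H]1O[C@@]1(C)CCC=C(C)C)=C\CO[Si](c1ccccc1)(c1ccccc1)C(C)(C)C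
A6 | alternative 3 | ring A alcohol with silyloxymethyl arm | C=C1CC[C@H](O)[C@@](C)(CCC=C(C)C)[C@@H]1CO[Si](c1ccccc1)(c1ccccc1)C(C)(C)C
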